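The vessel was closed and stirred at one temperature, and these flasks and questions stood before me.

| flask | starting material | free catalyst | time |
|---|---|---|---|
| alder | 0.0800 M | 1.60 × 10⁻⁴ M |  |
| larch | 0.0480 M | 1.60 × 10⁻⁴ M |  |
| maple | 0.0800 M | 2.40 × 10⁻⁴ M |  |
| ash | 0.120 M | 1.60 × 10⁻⁴ M |  |
| cedar | 0.0800 M | 3.30 × 10⁻⁴ M | 21 min |

| alder run: time / min | alder run: [target] / M | larch run: time / min | larch run: [target] / M | maple run: time / min | maple run: [target] / M | ash run: time / min | ash run: [target] / M |
|---|---|---|---|---|---|---|---|
| 1.2 | 0.0033 | 1.2 | 0.0024 | 1.2 | 0.0048 | 1.2 | 0.0041 |
| 3.6 | 0.0094 | 3.6 | 0.0084 | 3.6 | 0.0156 | 3.6 | 0.0116 |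
| 6.9 | 0.0182 | 6.9 | 0.0118 | 6.9 | 0.0272 | 6.9 | 0.0191 |
| 11 | 0.0255 | 11 | 0.0191 | 11 | 0.0378 | 11 | 0.0293 |
| 16 | 0.0340 | 16 | 0.0265 | 16 | 0.0477 | 16 | 0.0400 |
| 21 | 0.0393 | 21 | 0.0275 | 21 | 0.0533 | 21 | 0.0485 |

(each reading ± 0.001 M)

* apparent order in [free catalyst] of the starting rate, round the charge of the alder run (the rate where two percent of its starting material have turned into target)
* apparent order in [starting material] of the starting rate, round the charge of the alder run (the rate where two percent of its starting material have turned into target) (one fixed amount of target, the same in the runs compared)
* the larch run starts with 0.0320 M less of starting material than the alder run, and with no target. Compared where both hold the same amount of starting material, once fifteen percent of what the larch run was charged with has turned into target, is the larch run faster, slower or alike (within a tenth)?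
* target in the cedar run at 21 min, as a share of the starting material charged

- Overall: starting material -> target, with free catalyst as catalyst.
- Constant volume, constant temperature.
- Bound and free are read together.
- An order is taken over about fifteen percent of the charge, up and down.

I wrote the balance of the catalyst, charged in a smaller amount than the starting material. I supposed that a fixed amount z of the charge C is lost at the start, leaving working catalyst A = C − z, bound and free together. Alder and maple hold the same starting material, so on this supposition their curves should match once time is stretched by the ratio of their A values. Alder read 0.0393 M at 21 min, and a straight line between maple's readings passes that level at 11.8 min, so the stretch read 1.79. Setting that equal to the ratio of A values gave z = 5.82 × 10⁻⁵ M, the catalyst lost before any turnover, as a reading with the scatter of its readings. If the rate follows A, the order in catalyst is C/A, which for alder is 1.57, higher than the forecast's value.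

The forecast gave 1.2 in catalyst, 0.5 in starting material, larch faster, and 80 % for cedar, saying “That points to catalyst dying”.

The simulation gave 1.6, 0.37, faster and 73.3 %.

    free catalyst + starting material ⇌ catalyst-substrate complex, settled at all times (34.00 /M)
    catalyst-substrate complex ⇌ target + free catalyst (71.40 /min, 298.8 /M/min)
    free catalyst + impurity → spent catalyst
    2 starting material ⇌ idle substrate dimer, settled at all times (104.0 /M)

The catalyst order stood at 1.6 because the impurity, the limiting reagent of its step, turns free catalyst into spent catalyst at once, and the alder run without that step gives 1.0. In the balance, free catalyst, catalyst-substrate complex and spent catalyst add up to C; with spent catalyst equal to z, the first two add up to C − z. Cedar, charged with 3.30 × 10⁻⁴ M, therefore held, on the z I had read, A = 2.72 × 10⁻⁴ M, which is 1.50 times maple's A, so its 21 min counted as 31.4 min on maple's clock. Against 66.6 % read in maple at 21 min, cedar reached 73.3 %.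

The readings stem from a simulated flask for substances that don't exist; scatter was added.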